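What stands in the flask at the asked time, and how does the starting material divide between target and isomer of the product?

    second substrate + free catalyst ⇌ catalyst intermediate B (K1 = 18 M⁻¹, k1 = 25.7 M⁻¹ min⁻¹)
    catalyst intermediate A → free catalyst + target (k2 = 1.42 min⁻¹)
    target + free catalyst ⇌ isomer of the product + free catalyst, rate k3*[free catalyst]*[target] forward; the back reaction follows from the equilibrium constant (K3 = 0.32, k3 = 19.1 M⁻¹ min⁻¹)
    2 catalyst intermediate A ⇌ resting dimer, settled at all times (K4 = 1000 M⁻¹)
    starting material + free catalyst ⇌ catalyst intermediate A (K5 = 24.0 M⁻¹, k5 = 32.3 M⁻¹ min⁻¹)
    catalyst intermediate B → free catalyst + second product (k6 = 12.5 min⁻¹)

starting material 0.050 M (fed, over 1.0 h); second substrate 0.0500 M; free catalyst 1.2 mM; time 40 h; the fed solution adds 0.10 times the starting volume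

- which holds at 40 h: what has brought the reaction to rest, or that it has not come to rest (it is still moving / all of the starting material has reacted / forward and back rates have come level / no working catalyst is left)
- how much target there is at 40 h, in percent of the starting material charged
- how much isomer of the product there is at 40 h, in percent of the starting material charged

- a species is counted by the starting material in it: one resting dimer counts as two
- two of one species on the left: rate k times its square, two consumed each time
- charges are per starting volume, the dose included; the dosed solution carries all of it
- the reaction counts as stopped when no species that holds the starting material changes by six tenths of a point or more over the second half of the time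
- run time (flask): 40 h

The reckoning starts from the rates at one moment. Target meets free catalyst and becomes isomer of the product at a rate proportional to c(free catalyst)·c(target). The way back carries the same c(free catalyst), and its constant is the forward constant divided by the equilibrium constant, 0.32. At first the forward rate stands unopposed. As isomer gathers, the ratio of back rate to forward rate grows as c(isomer of the product)/(0.32·c(target)), and free catalyst cancels from it. The two rates come level when c(isomer of the product)/c(target) reaches 0.32. That puts 24.2% of the charge in the isomer and 75.8% in the target, provided the charge has reacted and the pair has had time.

Time is the first objection. The pair closes on its balance at the sum of both rate constants: the forward constant times c(free catalyst) times (one plus one over the equilibrium constant). Here c(free catalyst) is the charge, thinned by the feed's 0.10 of extra volume. Dividing 0.693 by that sum gives 0.134 h, the relaxation half-life, the time in which the pair closes half its distance from balance. The run of 40 h holds 299 of these.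

The second objection is that part of the catalyst is bound while the substrates last. Less free catalyst means a longer relaxation half-life while the substrates last, so the question is how long they last. The substrates should go early. By forward binding at the charged catalyst, starting material has a half-life of 0.30 h and second substrate 0.37 h, and the dosing takes 1.0 h, each far shorter than the run. No step removes catalyst, so the bound forms return it, and the estimate stands.

The forecast agrees: all of the starting material has reacted, with 75.8% of target (75% to 76.5%) and 24.2% of isomer (23.5% to 25%), since “The target and its isomer then relax in well under an hour or so of catalyst action”.

At 40 h the simulation of the flask gives all of the starting material has reacted, with 75.8% of target and 24.2% of isomer of the product. The split is thermodynamic control: with the way back from isomer to target struck out, the isomer reaches 100% instead of 24.2%. That way back keeps its pace through the relaxation half-life, 0.134 h with the flask's catalyst. The neighbour flask, with 0.0030 M of free catalyst, has a shorter half-life of 0.0538 h, and it holds 24.2% of isomer.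

The rate constants are those of an exercise; the result is computed.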